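**Retrosynthetic overview**
1. Feature: in the nine-membered ring (C1–C9, cyclobutane fused at C1/C9) the oxygen-bearing spiro carbon C8 is joined through C7–C6–C5 to the C3=C4 alkene. With C8 as a ketone this is a 5-en-1-one whose C5 oxygen marks an enol ether terminus, the retron of an anionic oxy-Cope shift that makes C5–C6 and breaks C3–C8.
2. Disconnections: the dihydropyran by hetero-Diels–Alder addition of the C8=CH2 alkene to the alkylidene triketone from syncarpic acid and 3-methylbutanal; the nine-membered ring by oxy-Cope rearrangement of a cis-2,3-dialkenylbicyclo[3.2.0]heptan-2-ol; that carbinol from the resolved cyclopentenone–isobutene photoadduct by C3 alkenylation and C8 ethynylation.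
3. Ring order: cyclobutane and cyclopentane together (step 1), nine-membered ring by five-to-nine expansion (step 11), dihydropyran (step 17).
4. Stereochemistry: C1 comes from the resolved photoadduct. The enol ether is made E (alkoxy cis to the methyl group) so that C2 can lie inside at C3 and give the Z ring alkene; this delivers C5 as the R ether, which is inverted by a Mitsunobu reaction. C9 is epimerised to the trans fusion after the ring expansion; C8 and C2′ are set in the cycloaddition.

Key step: step 11

Remark: adduct 4 denotes the diastereomer that carries the (1R,5R) skeleton; which of the two separated adducts this is has to be fixed by a crystal structure before it is taken on, and the minor head-to-head photoadduct is removed at the same chromatography.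

**Step 1**
Reactants: 1 cyclopent-2-en-1-one; 2 2-methylpropene
Product: 3 (±)-cis-6,6-dimethylbicyclo[3.2.0]heptan-2-one
Conditions: hν (Hg lamp, Pyrex filter), excess 2, CH2Cl2, −70 °C
Reagents that add atoms: none
Why: Enone–alkene [2+2] photocycloaddition through the enone triplet; the head-to-tail mode puts the CMe2 carbon on the enone β-carbon and the five–four fusion can only be cis, which fixes the relative configuration of C1 and C9 (racemic).

**Step 2**
Reactants: 3 (±)-cis-6,6-dimethylbicyclo[3.2.0]heptan-2-one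
Product: 4 (1R,5R)-6,6-dimethyl-2-exo-{[(S)-N-methyl-S-phenylsulfonimidoyl]methyl}bicyclo[3.2.0]heptan-2-endo-ol
Conditions: (S)-N,S-dimethyl-S-phenylsulfoximine, n-BuLi, THF, −78 °C; then 3; SiO2 separation of the two diastereomers
Reagents that add atoms: (S)-N,S-dimethyl-S-phenylsulfoximine, C[S@@](=O)(=NC)c1ccccc1
Why: Johnson sulfoximine resolution: 1,2-addition of the lithiated enantiopure sulfoximine to the convex face turns the two enantiomers of 3 into diastereomeric β-hydroxysulfoximines that should separate on silica.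

**Step 3**
Reactants: 4 the (1R,5R) sulfoximine adduct
Product: 5 (1R,5R)-6,6-dimethylbicyclo[3.2.0]heptan-2-one
Conditions: toluene, 110 °C (sealed tube)
Reagents that add atoms: none
Why: Thermal retro-addition of the β-hydroxysulfoximine releases the enantiopure ketone and the sulfoximine without touching C1 or C5.

**Step 4**
Reactants: 5 (1R,5R)-6,6-dimethylbicyclo[3.2.0]heptan-2-one
Product: 7 (1R,5R)-6,6-dimethyl-2-(trimethylsilyloxy)bicyclo[3.2.0]hept-2-ene, via lithium enolate 6 (not isolated)
Conditions: LDA, THF, −78 °C; then TMSCl, −78 → 0 °C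
Reagents that add atoms: chlorotrimethylsilane, C[Si](C)(C)Cl
Why: Kinetic deprotonation takes the C3 methylene hydrogen (the ring-fusion α-hydrogen would give a strained enolate) and O-silylation traps the enolate as its silyl enol ether.

**Step 5**
Reactants: 8 2,3-dibromoprop-1-ene; 9 (4-methoxyphenyl)methanol
Product: 10 1-{[(2-bromoprop-2-en-1-yl)oxy]methyl}-4-methoxybenzene
Conditions: NaH, THF/DMF, 0 °C → rt
Reagents that add atoms: none
Why: Williamson ether synthesis; the alkoxide displaces the allylic bromide and leaves the vinylic bromide untouched.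

**Step 6**
Reactants: 7 the silyl enol ether; 10 the 2-bromoallyl PMB ether
Product: 12 (1R,3S,5R)-3-exo-{3-[(4-methoxybenzyl)oxy]prop-1-en-2-yl}-6,6-dimethylbicyclo[3.2.0]heptan-2-one, via tributylstannyl enolate 11 (not isolated)
Conditions: Bu3SnF, PdCl2[P(o-tol)3]2 (cat.), toluene, 110 °C
Reagents that add atoms: none
Why: Pd-catalysed α-alkenylation of a ketone through its tin enolate (cross-coupling with a vinyl bromide); the C3–C bond is made on the convex exo face, and the base-free conditions neither epimerise C3 nor move the β,γ-double bond into conjugation.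

**Step 7**
Reactants: 12 the 3-exo-alkenyl ketone
Product: 14 (1R,5R)-2-endo-(tert-butyldimethylsilyloxy)-3-exo-{3-[(4-methoxybenzyl)oxy]prop-1-en-2-yl}-6,6-dimethyl-2-exo-[(trimethylsilyl)ethynyl]bicyclo[3.2.0]heptane, via lithium alkoxide 13 (not isolated)
Conditions: TMSC≡CH, n-BuLi, THF, −78 °C; then 12; then TBSOTf, −78 → 0 °C
Reagents that add atoms: ethynyltrimethylsilane, C#C[Si](C)(C)C; tert-butyldimethylsilyl trifluoromethanesulfonate, CC(C)(C)[Si](C)(C)OS(=O)(=O)C(F)(F)F
Why: 1,2-addition of a lithium acetylide: the rod-shaped nucleophile should attack C8 from the convex exo face, away from the folded cyclobutane (C10 methylene and the endo methyl on C11), which sets C8 with the alkynyl group cis to the C3 side chain and the oxygen endo; silylation in the same flask keeps the enyne alkoxide away from the base of step 8.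

**Step 8**
Reactants: 14 the silyl ether with the allyl ether side chain
Product: 15 (1R,5R)-2-endo-(tert-butyldimethylsilyloxy)-2-exo-ethynyl-3-exo-{(1E)-1-[(4-methoxybenzyl)oxy]prop-1-en-2-yl}-6,6-dimethylbicyclo[3.2.0]heptane
Conditions: KOtBu, DMSO, rt → 50 °C; aqueous work-up
Reagents that add atoms: none
Why: Base-mediated allyl-to-propenyl ether isomerisation through the potassium-chelated cis-alkoxyallyl anion, which is reprotonated at the terminal CH2 so that the PMB-oxy group ends cis to the new methyl group and trans to C3 (E enol ether); tert-butoxide also removes the C-silyl group.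

**Step 9**
Reactants: 15 the ethynyl enol ether
Product: 16 (1R,5R)-2-endo-(tert-butyldimethylsilyloxy)-2-exo-ethenyl-3-exo-{(1E)-1-[(4-methoxybenzyl)oxy]prop-1-en-2-yl}-6,6-dimethylbicyclo[3.2.0]heptane
Conditions: H2 (1 atm), Pd/CaCO3 poisoned with Pb(OAc)2, quinoline, EtOAc, rt
Reagents that add atoms: none
Why: Lindlar semihydrogenation stops at the terminal alkene; the trisubstituted enol ether and the benzyl-type ether are not reduced on the poisoned catalyst.

**Step 10**
Reactants: 16 the vinyl silyl ether
Product: 17 (1R,5R)-2-exo-ethenyl-3-exo-{(1E)-1-[(4-methoxybenzyl)oxy]prop-1-en-2-yl}-6,6-dimethylbicyclo[3.2.0]heptan-2-endo-ol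
Conditions: TBAF, THF, 0 °C → rt
Reagents that add atoms: none
Why: Fluoride-induced Si–O cleavage frees the tertiary alcohol under non-acidic conditions that leave the enol ether intact.

**Step 11**
Reactants: 17 the C8-vinyl C3-[(E)-alkoxypropenyl] carbinol
Product: 20 (1R,3Z,5R,9R)-5-[(4-methoxybenzyl)oxy]-4,11,11-trimethylbicyclo[7.2.0]undec-3-en-8-one, via potassium alkoxide 18 (not isolated), via potassium enolate 19 (not isolated)
Conditions: KH, 18-crown-6, THF, 0 → 50 °C; then AcOH, −78 °C
Reagents that add atoms: none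
Why: Deprotonation gives the crown-ether-separated potassium alkoxide 18, in which the C3–C8 bond is weakened so that the 1,5-diene C6=C7–C8–C3–C4=C5 undergoes a concerted [3,3] shift to enolate 19, forming C5–C6 and breaking C3–C8. The closest known reaction type is the anionic oxy-Cope ring expansion of cis-1,2-dialkenylcycloalkanols to medium-ring cycloalkenones. The nine-membered ring is not closed end to end; it arises by four-carbon enlargement of the cyclopentane inside a six-membered pericyclic array (C6, C7, C8, C3, C4, C5), and the cyclobutane is untouched. C5 is the only new stereocentre and is set by suprafacial transfer of the C3 configuration across C3–C4–C5: C6 bonds to the enol ether face from which C8 departs, and with C2 inside and the PMB-oxy group outside this gives the 5R ether. The step needs the Z ring alkene, which requires C2 on the inside position at C3; this is secured by the cis exo,exo placement of the two alkenyl groups on a nearly planar cyclopentane, where an eclipsed boat-like array with both ring bonds inside needs no ring distortion, and by the E enol ether, which leaves only hydrogen on the inside of C5 so that C2 meets no 1,3-clash there. The chair with C2 inside gives the same product, whereas the chair with C2 outside would give the E ring alkene and is the competing pathway to watch.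

**Step 12**
Reactants: 20 the cis-fused cyclononenone
Product: 21 (1R,3Z,5R,9S)-5-[(4-methoxybenzyl)oxy]-4,11,11-trimethylbicyclo[7.2.0]undec-3-en-8-one
Conditions: NaOMe (cat.), MeOH, rt
Reagents that add atoms: none
Why: Base epimerisation at C9 through the C8 enolate under thermodynamic control; the trans four–nine ring fusion is expected to be the more stable one, and C5 (γ to the ketone) is not touched.

**Step 13**
Reactants: 21 the trans-fused ketone
Product: 22 (1R,3Z,5R,9S)-5-[(4-methoxybenzyl)oxy]-4,11,11-trimethyl-8-methylidenebicyclo[7.2.0]undec-3-ene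
Conditions: Ph3PCH3Br, KOtBu, toluene, 80 °C
Reagents that add atoms: methyltriphenylphosphonium bromide, C[P+](c1ccccc1)(c1ccccc1)c1ccccc1.[Br-]
Why: Wittig methylenation of the C8 ketone; any enolisation under the basic conditions only returns the already preferred trans-fused C9 epimer.

**Step 14**
Reactants: 22 the PMB ether diene
Product: 23 (1R,3Z,5R,9S)-4,11,11-trimethyl-8-methylidenebicyclo[7.2.0]undec-3-en-5-ol
Conditions: DDQ, CH2Cl2/pH 7 buffer, 0 °C
Reagents that add atoms: none
Why: Oxidative cleavage of the electron-rich PMB ether by hydride abstraction and hydrolysis of the oxocarbenium ion; the isolated alkenes are inert at this temperature.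

**Step 15**
Reactants: 23 the 5R allylic alcohol
Product: 24 (1R,3Z,5S,9S)-4,11,11-trimethyl-8-methylidenebicyclo[7.2.0]undec-3-en-5-yl 4-nitrobenzoate
Conditions: 4-nitrobenzoic acid, PPh3, DIAD, THF, 0 °C → rt
Reagents that add atoms: 4-nitrobenzoic acid, O=C(O)c1ccc(cc1)[N+](=O)[O-]
Why: Mitsunobu reaction; the carboxylate displaces the oxyphosphonium group at C5 in an SN2 step, so the C5 configuration is inverted from R to S.

**Step 16**
Reactants: 24 the 4-nitrobenzoate
Product: 25 (1R,3Z,5S,9S)-4,11,11-trimethyl-8-methylidenebicyclo[7.2.0]undec-3-en-5-ol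
Conditions: K2CO3, MeOH, rt
Reagents that add atoms: none
Why: Transesterification cleaves the activated ester at the acyl carbon, so the C5–O bond and its configuration are retained.

**Step 17**
Reactants: 25 the 5S dienol; 26 syncarpic acid; 27 3-methylbutanal
Product: 29 tomentodione P, via alkylidene triketone 28 (not isolated)
Conditions: L-proline (cat.), 4 Å molecular sieves, toluene, 80 °C
Reagents that add atoms: none
Why: Knoevenagel condensation gives the electron-poor oxadiene 28, which should add to the 1,1-disubstituted C8=CH2 alkene in an inverse-electron-demand hetero-Diels–Alder reaction with oxygen going to the more substituted C8; this closes the dihydropyran and sets C8 and C2′ under substrate control (face of the exocyclic alkene and endo/exo orientation of the isobutyl group), so the target should be separable from any epimers.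

**Compound list**
1 | cyclopent-2-en-1-one | O=C1C=CCC1 | starting material
2 | 2-methylpropene | C=C(C)C | starting material
3 | (±)-cis-6,6-dimethylbicyclo[3.2.0]heptan-2-one (racemate) | O=C1CCC2C1CC2(C)C | intermediate
4 | (1R,5R)-6,6-dimethyl-2-exo-{[(S)-N-methyl-S-phenylsulfonimidoyl]methyl}bicyclo[3.2.0]heptan-2-endo-ol | C1C[C@@H]2[C@@H](CC2(C)C)[C@]1(O)C[S@@](=O)(=NC)c3ccccc3 | intermediate
5 | (1R,5R)-6,6-dimethylbicyclo[3.2.0]heptan-2-one | O=C1CC[C@@H]2[C@H]1CC2(C)C | intermediate
6 | lithium (1R,5R)-6,6-dimethylbicyclo[3.2.0]hept-2-en-2-olate (not isolated) | [Li+].[O-]C1=CC[C@@H]2[C@H]1CC2(C)C | intermediate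
7 | (1R,5R)-6,6-dimethyl-2-(trimethylsilyloxy)bicyclo[3.2.0]hept-2-ene | C[Si](C)(C)OC1=CC[C@@H]2[C@H]1CC2(C)C | intermediate
8 | 2,3-dibromoprop-1-ene | BrCC(Br)=C | starting material
9 | (4-methoxyphenyl)methanol | COc1ccc(CO)cc1 | starting material
10 | 1-{[(2-bromoprop-2-en-1-yl)oxy]methyl}-4-methoxybenzene | COc1ccc(COCC(Br)=C)cc1 | intermediate
11 | tributyl{[(1R,5R)-6,6-dimethylbicyclo[3.2.0]hept-2-en-2-yl]oxy}stannane (not isolated) | CCCC[Sn](CCCC)(CCCC)OC1=CC[C@@H]2[C@H]1CC2(C)C | intermediate
12 | (1R,3S,5R)-3-exo-{3-[(4-methoxybenzyl)oxy]prop-1-en-2-yl}-6,6-dimethylbicyclo[3.2.0]heptan-2-one | C=C(COCc3ccc(OC)cc3)[C@@H]1C[C@@H]2[C@@H](CC2(C)C)C1=O | intermediate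
13 | lithium 2-endo-alkoxide from acetylide addition to 12 (alkynyl exo; not isolated) | C=C(COCc3ccc(OC)cc3)[C@@H]1C[C@@H]2[C@@H](CC2(C)C)[C@]1([O-])C#C[Si](C)(C)C.[Li+] | intermediate
14 | (1R,5R)-2-endo-(tert-butyldimethylsilyloxy)-3-exo-{3-[(4-methoxybenzyl)oxy]prop-1-en-2-yl}-6,6-dimethyl-2-exo-[(trimethylsilyl)ethynyl]bicyclo[3.2.0]heptane | C=C(COCc3ccc(OC)cc3)[C@@H]1C[C@@H]2[C@@H](CC2(C)C)[C@]1(O[Si](C)(C)C(C)(C)C)C#C[Si](C)(C)C | intermediate
15 | (1R,5R)-2-endo-(tert-butyldimethylsilyloxy)-2-exo-ethynyl-3-exo-{(1E)-1-[(4-methoxybenzyl)oxy]prop-1-en-2-yl}-6,6-dimethylbicyclo[3.2.0]heptane | C/C(=C\OCc3ccc(OC)cc3)[C@@H]1C[C@@H]2[C@@H](CC2(C)C)[C@]1(O[Si](C)(C)C(C)(C)C)C#C | intermediate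
16 | (1R,5R)-2-endo-(tert-butyldimethylsilyloxy)-2-exo-ethenyl-3-exo-{(1E)-1-[(4-methoxybenzyl)oxy]prop-1-en-2-yl}-6,6-dimethylbicyclo[3.2.0]heptane | C/C(=C\OCc3ccc(OC)cc3)[C@@H]1C[C@@H]2[C@@H](CC2(C)C)[C@]1(O[Si](C)(C)C(C)(C)C)C=C | intermediate
17 | (1R,5R)-2-exo-ethenyl-3-exo-{(1E)-1-[(4-methoxybenzyl)oxy]prop-1-en-2-yl}-6,6-dimethylbicyclo[3.2.0]heptan-2-endo-ol (key-step precursor) | C/C(=C\OCc3ccc(OC)cc3)[C@@H]1C[C@@H]2[C@@H](CC2(C)C)[C@]1(O)C=C | intermediate
18 | potassium alkoxide of 17 (not isolated) | C/C(=C\OCc3ccc(OC)cc3)[C@@H]1C[C@@H]2[C@@H](CC2(C)C)[C@]1([O-])C=C.[K+] | intermediate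
19 | potassium (1R,3Z,5R,7E,9R)-5-[(4-methoxybenzyl)oxy]-4,11,11-trimethylbicyclo[7.2.0]undeca-3,7-dien-8-olate (not isolated) | C/C1=C/C[C@@H]2[C@@H](CC2(C)C)/C([O-])=C\C[C@H]1OCc3ccc(OC)cc3.[K+] | intermediate
20 | (1R,3Z,5R,9R)-5-[(4-methoxybenzyl)oxy]-4,11,11-trimethylbicyclo[7.2.0]undec-3-en-8-one (cis-fused; key-step product) | C/C1=C/C[C@@H]2[C@@H](CC2(C)C)C(=O)CC[C@H]1OCc3ccc(OC)cc3 | intermediate
21 | (1R,3Z,5R,9S)-5-[(4-methoxybenzyl)oxy]-4,11,11-trimethylbicyclo[7.2.0]undec-3-en-8-one (trans-fused) | C/C1=C/C[C@@H]2[C@H](CC2(C)C)C(=O)CC[C@H]1OCc3ccc(OC)cc3 | intermediate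
22 | (1R,3Z,5R,9S)-5-[(4-methoxybenzyl)oxy]-4,11,11-trimethyl-8-methylidenebicyclo[7.2.0]undec-3-ene | C/C1=C/C[C@@H]2[C@H](CC2(C)C)C(=C)CC[C@H]1OCc3ccc(OC)cc3 | intermediate
23 | (1R,3Z,5R,9S)-4,11,11-trimethyl-8-methylidenebicyclo[7.2.0]undec-3-en-5-ol | C/C1=C/C[C@@H]2[C@H](CC2(C)C)C(=C)CC[C@H]1O | intermediate
24 | (1R,3Z,5S,9S)-4,11,11-trimethyl-8-methylidenebicyclo[7.2.0]undec-3-en-5-yl 4-nitrobenzoate | C/C1=C/C[C@@H]2[C@H](CC2(C)C)C(=C)CC[C@@H]1OC(=O)c3ccc(cc3)[N+](=O)[O-] | intermediate
25 | (1R,3Z,5S,9S)-4,11,11-trimethyl-8-methylidenebicyclo[7.2.0]undec-3-en-5-ol | C/C1=C/C[C@@H]2[C@H](CC2(C)C)C(=C)CC[C@@H]1O | intermediate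
26 | syncarpic acid (2,2,4,4-tetramethylcyclohexane-1,3,5-trione) | CC1(C)C(=O)CC(=O)C(C)(C)C1=O | starting material
27 | 3-methylbutanal | CC(C)CC=O | starting material
28 | 4,4,6,6-tetramethyl-2-(3-methylbutylidene)cyclohexane-1,3,5-trione (not isolated) | CC(C)CC=C1C(=O)C(C)(C)C(=O)C(C)(C)C1=O | intermediate
29 | tomentodione P | C/C1=C/C[C@@H]2[C@H](CC2(C)C)[C@]2(CC[C@@H]1O)C[C@H](CC(C)C)C1=C(O2)C(C)(C)C(=O)C(C)(C)C1=O | target

**Step count**
Total: 17 steps. Longest linear sequence: 16 steps (steps 1–4 and 6–17; step 5 is a one-step branch).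

**Steps most likely to fail**

Step 11. The alkoxide may rearrange through the chair-like array in which C2 lies outside at C3, which would happen if the cyclopentane puckers instead of eclipsing. This forms the E ring alkene and, with the same enol ether, the 5S ether. Fallback, from 17 back to 25: the E isomer is used rather than suppressed. The same treatment of 17 would then give the cis-fused E ketone F1. NaOMe in MeOH epimerises C9 to the trans-fused E ketone F2. Thiyl-radical equilibration of the strained E alkene (PhSSPh, hν, benzene) should give the more stable trans-fused Z ketone F3, in which C5 already has the S configuration. Wittig methylenation (Ph3PCH3Br, KOtBu, toluene) gives the Z diene PMB ether F4, and DDQ cleavage of its PMB group gives 25 directly, so steps 15 and 16 are not needed.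

Step 7. The acetylide may attack anti to the C3 side chain, on the concave face, which would give the trans-dialkenyl series and, after step 11, the wrong ring alkene.

Step 17. The cycloaddition may show poor discrimination between the two faces of the C8=CH2 alkene or between the endo and exo orientations of the isobutyl group, giving mainly C8 or C2′ epimers; a second syncarpic acid may also add to 28. Fallback, from 22 back to 29: the cycloaddition is run on the PMB ether 22, whose protected 5R substituent changes the ring conformation and the facial bias. 22, 26 and 27 under the conditions of step 17 give the PMB-protected adduct F5. DDQ gives the 5R alcohol adduct F6. Mitsunobu inversion with 4-nitrobenzoic acid, PPh3 and DIAD gives the 4-nitrobenzoate adduct F7, and K2CO3 in MeOH gives 29.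

**Further compounds**
F1 | step 11 | (1R,3E,5S,9R)-5-[(4-methoxybenzyl)oxy]-4,11,11-trimethylbicyclo[7.2.0]undec-3-en-8-one | C/C1=C\C[C@@H]2[C@@H](CC2(C)C)C(=O)CC[C@@H]1OCc3ccc(OC)cc3
F2 | step 11 | (1R,3E,5S,9S)-5-[(4-methoxybenzyl)oxy]-4,11,11-trimethylbicyclo[7.2.0]undec-3-en-8-one | C/C1=C\C[C@@H]2[C@H](CC2(C)C)C(=O)CC[C@@H]1OCc3ccc(OC)cc3
F3 | step 11 | (1R,3Z,5S,9S)-5-[(4-methoxybenzyl)oxy]-4,11,11-trimethylbicyclo[7.2.0]undec-3-en-8-one | C/C1=C/C[C@@H]2[C@H](CC2(C)C)C(=O)CC[C@@H]1OCc3ccc(OC)cc3
F4 | step 11 | (1R,3Z,5S,9S)-5-[(4-methoxybenzyl)oxy]-4,11,11-trimethyl-8-methylidenebicyclo[7.2.0]undec-3-ene | C/C1=C/C[C@@H]2[C@H](CC2(C)C)C(=C)CC[C@@H]1OCc3ccc(OC)cc3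
F5 | step 17 | 5-epi-tomentodione P 4-methoxybenzyl ether | C/C1=C/C[C@@H]2[C@H](CC2(C)C)[C@]2(CC[C@H]1OCc3ccc(OC)cc3)C[C@H](CC(C)C)C1=C(O2)C(C)(C)C(=O)C(C)(C)C1=O
F6 | step 17 | 5-epi-tomentodione P | C/C1=C/C[C@@H]2[C@H](CC2(C)C)[C@]2(CC[C@H]1O)C[C@H](CC(C)C)C1=C(O2)C(C)(C)C(=O)C(C)(C)C1=O
F7 | step 17 | tomentodione P 4-nitrobenzoate | C/C1=C/C[C@@H]2[C@H](CC2(C)C)[C@]2(CC[C@@H]1OC(=O)c3ccc(cc3)[N+](=O)[O-])C[C@H](CC(C)C)C1=C(O2)C(C)(C)C(=O)C(C)(C)C1=O
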